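An excess of 95% means c(right-handed substrate) standing 39.0 times c(left-handed substrate). So this kinetic resolution had 1.59 decades to go, the powers of ten by which that ratio had to climb from its start at one.

- alpha: left-handed substrate 0.44 M; right-handed substrate 0.44 M; reagent 0.484 M; precatalyst 5.7 mM; added ligand 7.5 mM; run made earlier
- flask: left-handed substrate 0.44 M; reagent 0.484 M; precatalyst 5.7 mM; added ligand 15 mM; right-handed substrate 0.44 M; time 6.0 d

- alpha (time / h: right-handed substrate / %, left-handed substrate / %, left-handed product / %): 2.50: 49.6, 50.8, 0; 4.00: 50.7, 49.2, 0.3; 8.00: 50.1, 46.6, 3.0; 15.0: 50.0, 42.9, 5.8; 30.0: 51.4, 28.0, 16.9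

(scatter of a reading: 1 percentage point)

- whether the excess of right-handed substrate over left-handed substrate among what is left of the two reaches 95% by 6.0 d (no / yes)
- the highest excess of right-handed substrate over left-handed substrate among what is left of the two up to 6.0 d

- free catalyst is single-handed; left-handed substrate and right-handed substrate are mirror images of each other, charged as a racemate, each of them at the stated concentration
- no earlier run changes the charge of added ligand; that part of a forecast is a guess

I set the times of alpha in a row. The first rung was hours: alpha showed 0.3% of left-handed product at 4.00 h, inside the scatter, so the reaction in alpha took about that long to get going. The next rung was days: from 8.00 h to 30.0 h the ratio in alpha climbed at a read pace of 0.253 d⁻¹ in decades, so by my estimate one decade at that pace meant 3.95 d, far longer than that start. The last rung lay beyond the run: c(right-handed substrate) read 51.4% at 30.0 h against 49.6% at 2.50 h, no fall outside the scatter, so the climb in alpha was the fall of c(left-handed substrate).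

At that pace my own reckoning needed 6.28 d for the decades to go, a little longer than the 6.0 d allowed. So I expected the flask to fall just short, but its added ligand was twice that of alpha, and no earlier run changed that charge.

The forecast said no, with a top of 80% in a range from 55% to 99%, and it added “The ligand effect is a guess”. Its top stood for 0.954 decades, fewer than the 1.52 that my reckoning gave for 6.0 d, so the two of us agreed on the answer but differed on the top.

The flask gave yes, with a top of 96.8%. It reached 95% at 5.29 d, when right-handed substrate stood at 47.6% of both substrates charged.

    free catalyst + added ligand ⇌ idle complex (K = 14.0 M⁻¹, k = 0.00440 M⁻¹ s⁻¹)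
    left-handed product ⇌ right-handed product (k = 1.00 × 10⁻⁵ s⁻¹)
    free catalyst + left-handed substrate ⇌ catalyst intermediate A (K = 36.0 M⁻¹, k = 0.00710 M⁻¹ s⁻¹)
    reagent + catalyst intermediate A → free catalyst + left-handed product (k = 0.00440 M⁻¹ s⁻¹)
    precatalyst → free catalyst (k = 1.40 × 10⁻⁵ s⁻¹)
    free catalyst + right-handed substrate ⇌ catalyst intermediate B (K = 2.00 M⁻¹, k = 0.0210 M⁻¹ s⁻¹)
    reagent + catalyst intermediate B → free catalyst + right-handed product (k = 2.20 × 10⁻⁴ M⁻¹ s⁻¹)

So the flask covered the decades to go at an average 0.301 d⁻¹, faster than the pace read from alpha. In the flask the excess of 75.0% at 3.00 d stood for 0.845 decades, about half of them, and the top stood for 1.79 decades.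

The data come from a simulation with made-up constants.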